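**Retrosynthetic overview**
1. The C3=C4 double bond is traced back to a chroman with a phenylsulfonyl group at C4 (loss of benzenesulfinic acid). Phenyl vinyl sulfone can then deliver the C3–C4 unit at the oxidation level of acetylene.
2. Key disconnection: C2–C3 and C4–C4a of the pyran ring (ring C) are made together. The reaction is a redox-neutral photoredox (4+2) radical annulation of the N-hydroxyphthalimide ester of an α-aryloxyisobutyric acid with the vinyl sulfone; CO2 and sulfinate are traceless handles.
3. Enabling feature: C2 is a fully substituted carbon bound to ring oxygen O1 and two methyl groups, so it becomes a stabilised, nucleophilic tertiary radical once a carboxyl group leaves it. C4a is the only hydrogen-bearing carbon of ring A and lies ortho to O1 and 5-OH and para to 7-OH, so it captures the electrophilic C4 radical, and the same oxygens later expel sulfinate from C4.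
4. The acid comes from etherification of the non-chelated 4-OH (para to the carbonyl) of a 3-prenyl-2,4,6-trihydroxybenzophenone. That ketone comes from C-prenylation of the Houben–Hoesch product of phloroglucinol and O-tosyl-3-hydroxybenzonitrile.
5. Ring order: rings A and B are bought. Ring C is the only ring formed (step 7) and receives its double bond in step 8.

Key step: step 7

Remark on the chemistry: the target has no stereocentre. The only stereocentre of the route (C4 of 13) is formed as a racemate and is erased in step 8. Chromene numbering (O1, C2, C3, C4, C4a, C5–C8, C8a) is used. Ring A is the phloroglucinol ring, ring B the 3-hydroxyphenyl ring, ring C the pyran ring.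

**Step 1**
Reactants: 1 3-hydroxybenzonitrile
Product: 2 3-cyanophenyl 4-methylbenzenesulfonate
Conditions: TsCl (1.1 equiv), K2CO3 (1.5 equiv), acetone, rt
Reagents that add atoms: p-toluenesulfonyl chloride, Cc1ccc(cc1)S(=O)(=O)Cl
Why: O-Sulfonylation of the phenoxide (Schotten–Baumann-type tosylation) should mask the ring B phenol with a group that is inert to HCl/ZnCl2 and to the mild bases of steps 3 and 4 yet falls to hot hydroxide in step 5.

**Step 2**
Reactants: 2 3-cyanophenyl 4-methylbenzenesulfonate; 3 phloroglucinol (benzene-1,3,5-triol)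
Product: 5 3-(2,4,6-trihydroxybenzoyl)phenyl 4-methylbenzenesulfonate, via ketiminium chloride 4 (not isolated)
Conditions: ZnCl2, dry HCl (g), Et2O, 0 °C to rt; then H2O, reflux
Reagents that add atoms: water, O
Why: Houben–Hoesch acylation: the nitrile activated by HCl/ZnCl2 attacks one of the three equivalent carbons of phloroglucinol, the precipitating ketiminium salt 4 is deactivated against a second acylation, and boiling water hydrolyses it to the ketone while the aryl tosylate is untouched by acid.

**Step 3**
Reactants: 5 3-(2,4,6-trihydroxybenzoyl)phenyl 4-methylbenzenesulfonate; 6 prenyl bromide (1-bromo-3-methylbut-2-ene)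
Product: 7 3-[2,4,6-trihydroxy-3-(3-methylbut-2-en-1-yl)benzoyl]phenyl 4-methylbenzenesulfonate
Conditions: KOH (1.0 equiv), 6 (0.9 equiv), MeOH–H2O, 0 °C to rt, Ar
Reagents that add atoms: none
Why: C-Alkylation of an ambident acylphloroglucinolate with an allylic bromide (SN2): one equivalent of KOH ionises only the vinylogous-acid system of ring A, the protic medium shields the oxygens by hydrogen bonding so that carbon attacks, C3 and C5 are equivalent, and a deficit of 6 should hold back the second prenylation.

**Step 4**
Reactants: 7 3-[2,4,6-trihydroxy-3-(3-methylbut-2-en-1-yl)benzoyl]phenyl 4-methylbenzenesulfonate; 8 ethyl 2-bromo-2-methylpropanoate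
Product: 9 ethyl 2-{3,5-dihydroxy-2-(3-methylbut-2-en-1-yl)-4-[3-(tosyloxy)benzoyl]phenoxy}-2-methylpropanoate
Conditions: K2CO3 (1.2 equiv), 8 (1.5 equiv), DMF, 70 °C, Ar
Reagents that add atoms: none
Why: Williamson-type etherification with a tertiary α-bromo ester as practised for fibrate esters: carbonate ionises the most acidic, non-chelated 4-OH para to the carbonyl, the 2- and 6-OH groups are hydrogen-bonded and crowded by the aroyl group, and the ring B oxygen is blocked as its tosylate.

**Step 5**
Reactants: 9 ethyl 2-{3,5-dihydroxy-2-(3-methylbut-2-en-1-yl)-4-[3-(tosyloxy)benzoyl]phenoxy}-2-methylpropanoate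
Product: 10 2-[3,5-dihydroxy-4-(3-hydroxybenzoyl)-2-(3-methylbut-2-en-1-yl)phenoxy]-2-methylpropanoic acid
Conditions: NaOH (2 M aq, 8 equiv), 1,4-dioxane, 80 °C, Ar; then 1 M HCl, 0 °C
Reagents that add atoms: sodium hydroxide, [Na+].[OH-]
Why: Saponification of the ester (BAc2) and hydroxide attack at sulfur of the aryl tosylate should run in the same flask, the alcohol-free cosolvent avoids alkyl tosylates that could alkylate the phenoxides, and ether, ketone and prenyl group are inert to base.

**Step 6**
Reactants: 10 2-[3,5-dihydroxy-4-(3-hydroxybenzoyl)-2-(3-methylbut-2-en-1-yl)phenoxy]-2-methylpropanoic acid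
Product: 11 1,3-dioxoisoindolin-2-yl 2-[3,5-dihydroxy-4-(3-hydroxybenzoyl)-2-(3-methylbut-2-en-1-yl)phenoxy]-2-methylpropanoate
Conditions: N-hydroxyphthalimide (1.1 equiv), N,N'-diisopropylcarbodiimide (1.1 equiv), THF, 0 °C to rt
Reagents that add atoms: N-hydroxyphthalimide, O=C1c2ccccc2C(=O)N1O
Why: Carbodiimide-mediated active ester formation (Steglich-type, run without DMAP): the acidic and α-nucleophilic N-hydroxyphthalimide should intercept the O-acylisourea far faster than the chelated or weakly nucleophilic phenols, as in active-ester formation beside an unprotected tyrosine.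

**Step 7**
Reactants: 11 1,3-dioxoisoindolin-2-yl 2-[3,5-dihydroxy-4-(3-hydroxybenzoyl)-2-(3-methylbut-2-en-1-yl)phenoxy]-2-methylpropanoate; 12 phenyl vinyl sulfone
Product: 13 rac-[5,7-dihydroxy-2,2-dimethyl-8-(3-methylbut-2-en-1-yl)-4-(phenylsulfonyl)chroman-6-yl](3-hydroxyphenyl)methanone
Conditions: fac-Ir(ppy)3 (1 mol %), 12 (3 equiv), DMSO (0.2 M), 450 nm LEDs, Ar, rt
Reagents that add atoms: none
Why: Photoexcited fac-Ir(ppy)3 reduces the N-acyloxyphthalimide of 11, which sheds phthalimide anion and CO2 and leaves the tertiary α-aryloxy radical at the future C2; this nucleophilic radical adds to the CH2 end of electron-poor 12 (C2–C3 bond), the electrophilic α-sulfonyl radical then attacks the one free carbon of ring A (C4–C4a bond), and tetravalent iridium oxidises the cyclohexadienyl radical before phthalimide anion removes the proton, so the step is redox-neutral and needs no oxidant that would harm the phenols. The closest known reaction type is the photoredox (4+2) radical annulation of α-aryloxyalkyl radicals from N-hydroxyphthalimide esters with electron-poor alkenes to chromans, the oxygen counterpart of the N-arylaminoalkyl radical/alkene route to tetrahydroquinolines (radical addition followed by homolytic aromatic substitution). Ring C closes by six-membered ortho attack (formally 6-endo-trig on the C4a–C8a bond), helped by the gem-dimethyl effect, whereas 5-exo ipso attack at C8a is reversible and unproductive because an aryl shift from O to C would cost an alkoxyl radical. C4 of 13 is the only new stereocentre, nothing controls it, and the racemate is accepted because step 8 erases it. The step needs intermolecular capture of the C2 radical to beat its 6-exo addition to, or 1,5-hydrogen abstraction from, the neighbouring prenyl group, which the polarity match with 12 (in excess, at high concentration) against the mismatch with an electron-rich trisubstituted alkene should secure, and the regiochemistry is fixed because the other ortho carbon carries the prenyl group while C4a is activated by O1, 5-OH and 7-OH. The sulfone keeps C3–C4 saturated during irradiation so that the light-sensitive chromene is never exposed, and DMSO hydrogen-bonds the phenolic O–H groups and so slows hydrogen transfer to the carbon radicals.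

**Step 8**
Reactants: 13 rac-[5,7-dihydroxy-2,2-dimethyl-8-(3-methylbut-2-en-1-yl)-4-(phenylsulfonyl)chroman-6-yl](3-hydroxyphenyl)methanone
Product: 15 [5,7-dihydroxy-2,2-dimethyl-8-(3-methylbut-2-en-1-yl)-2H-chromen-6-yl](3-hydroxyphenyl)methanone (target), via ortho-quinone methide 14 (not isolated)
Conditions: DBU (3 equiv), MeCN, 50 °C, Ar, dark; then aq citric acid
Reagents that add atoms: none
Why: Base-induced elimination of sulfinate from a 2-(1-sulfonylalkyl)phenol, the standard entry to ortho-quinone methides: the 5-phenoxide (backed by O1 and 7-O) expels benzenesulfinate from C4 to give 14, DBU then removes the vinylogously acidified C3–H so that ring A rearomatises to the conjugated 2H-chromene, the C4 stereocentre vanishes and the prenyl group is untouched.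

**Compound list**
1 | 3-hydroxybenzonitrile | N#Cc1cccc(O)c1 | starting material
2 | 3-cyanophenyl 4-methylbenzenesulfonate | N#Cc1cccc(OS(=O)(=O)c2ccc(C)cc2)c1 | intermediate
3 | phloroglucinol | Oc1cc(O)cc(O)c1 | starting material
4 | ketiminium chloride of 5 (not isolated) | [Cl-].[NH2+]=C(c1cccc(OS(=O)(=O)c2ccc(C)cc2)c1)c1c(O)cc(O)cc1O | intermediate
5 | 3-(2,4,6-trihydroxybenzoyl)phenyl 4-methylbenzenesulfonate | O=C(c1cccc(OS(=O)(=O)c2ccc(C)cc2)c1)c1c(O)cc(O)cc1O | intermediate
6 | prenyl bromide | CC(C)=CCBr | starting material
7 | 3-[2,4,6-trihydroxy-3-(3-methylbut-2-en-1-yl)benzoyl]phenyl 4-methylbenzenesulfonate | CC(C)=CCc1c(O)cc(O)c(C(=O)c2cccc(OS(=O)(=O)c3ccc(C)cc3)c2)c1O | intermediate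
8 | ethyl 2-bromo-2-methylpropanoate | CCOC(=O)C(C)(C)Br | starting material
9 | ethyl 2-{3,5-dihydroxy-2-(3-methylbut-2-en-1-yl)-4-[3-(tosyloxy)benzoyl]phenoxy}-2-methylpropanoate | CC(C)=CCc1c(OC(C)(C)C(=O)OCC)cc(O)c(C(=O)c2cccc(OS(=O)(=O)c3ccc(C)cc3)c2)c1O | intermediate
10 | 2-[3,5-dihydroxy-4-(3-hydroxybenzoyl)-2-(3-methylbut-2-en-1-yl)phenoxy]-2-methylpropanoic acid | CC(C)=CCc1c(OC(C)(C)C(=O)O)cc(O)c(C(=O)c2cccc(O)c2)c1O | intermediate
11 | 1,3-dioxoisoindolin-2-yl ester of 10 | CC(C)=CCc1c(OC(C)(C)C(=O)ON2C(=O)c3ccccc3C2=O)cc(O)c(C(=O)c2cccc(O)c2)c1O | intermediate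
12 | phenyl vinyl sulfone | C=CS(=O)(=O)c1ccccc1 | starting material
13 | rac-[5,7-dihydroxy-2,2-dimethyl-8-(3-methylbut-2-en-1-yl)-4-(phenylsulfonyl)chroman-6-yl](3-hydroxyphenyl)methanone (racemic at C4) | CC(C)=CCc1c(O)c(C(=O)c2cccc(O)c2)c(O)c2c1OC(C)(C)CC2S(=O)(=O)c1ccccc1 | intermediate
14 | 7-hydroxy-6-(3-hydroxybenzoyl)-2,2-dimethyl-8-(3-methylbut-2-en-1-yl)-2,3-dihydro-5H-chromen-5-one (ortho-quinone methide, not isolated) | CC(C)=CCC1=C2OC(C)(C)CC=C2C(=O)C(C(=O)c2cccc(O)c2)=C1O | intermediate
15 | [5,7-dihydroxy-2,2-dimethyl-8-(3-methylbut-2-en-1-yl)-2H-chromen-6-yl](3-hydroxyphenyl)methanone | CC(C)=CCc1c(O)c(C(=O)c2cccc(O)c2)c(O)c2c1OC(C)(C)C=C2 | target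

Total step count: 8. Longest linear sequence: 8 steps (1 to 15).

**Steps most likely to fail**

**Step 7.** The C2 radical may be consumed inside the molecule, by hydrogen transfer from the benzylic-allylic CH2 or by addition to the prenyl double bond. It may also be over-oxidised to the oxocarbenium ion, or the adduct radical may telomerise with 12 instead of closing on ring A.

The fallback gives up the radical annulation and builds ring C by the classical pericyclic cascade, setting out from 7.
- O-Alkylation of the 4-OH with 3-chloro-3-methylbut-1-yne (K2CO3, KI, acetone, reflux) should give 3-{2,6-dihydroxy-3-(3-methylbut-2-en-1-yl)-4-[(2-methylbut-3-yn-2-yl)oxy]benzoyl}phenyl 4-methylbenzenesulfonate F1.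
- Heating in xylene should trigger the aromatic propargyl Claisen rearrangement to the free ortho carbon, a 1,5-hydrogen shift and an oxa-6π electrocyclisation. This leads to 3-{[5,7-dihydroxy-2,2-dimethyl-8-(3-methylbut-2-en-1-yl)-2H-chromen-6-yl]carbonyl}phenyl 4-methylbenzenesulfonate F2.
- NaOH in dioxane–water at 80 °C removes the tosyl group, and the route is rejoined at 15.

**Step 4.** Substitution at the tertiary bromide may be slower than base-induced loss of HBr from 8. Forcing the reaction may spread alkylation to the ortho hydroxyl groups.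

The fallback changes the electrophile to the gem-dichloroepoxide of the Bargellini reaction, which is opened by phenoxides at its tertiary carbon and gives the acid directly. It sets out from 7.
- 1,1,1-Trichloro-2-methylpropan-2-ol and powdered NaOH in acetone (0 °C to rt) should give 2-{3,5-dihydroxy-2-(3-methylbut-2-en-1-yl)-4-[3-(tosyloxy)benzoyl]phenoxy}-2-methylpropanoic acid F3.
- Hot aqueous NaOH in dioxane then cleaves the tosylate, and the route is rejoined at 10.

**Step 3.** A second prenylation at C5, geminal dialkylation with loss of aromaticity, and O-prenylation may erode the monoalkylation.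

The fallback delivers exactly one prenyl group by a sigmatropic route, setting out from 5.
- Etherification of the 4-OH with 3-chloro-3-methylbut-1-yne (K2CO3, KI, acetone, 40 °C) should give 3-{2,6-dihydroxy-4-[(2-methylbut-3-yn-2-yl)oxy]benzoyl}phenyl 4-methylbenzenesulfonate F4.
- Semihydrogenation (H2, Pd/CaCO3 poisoned with Pb(OAc)2, quinoline, EtOAc, rt) should give 3-{2,6-dihydroxy-4-[(2-methylbut-3-en-2-yl)oxy]benzoyl}phenyl 4-methylbenzenesulfonate F5.
- An aromatic Claisen rearrangement (toluene, 110 °C) moves the allyl unit with inversion to one of the two equivalent ortho carbons and frees the 4-OH, and the route is rejoined at 7.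

**Further compounds**
F1 | step 7 | 3-{2,6-dihydroxy-3-(3-methylbut-2-en-1-yl)-4-[(2-methylbut-3-yn-2-yl)oxy]benzoyl}phenyl 4-methylbenzenesulfonate | CC(C)=CCc1c(OC(C)(C)C#C)cc(O)c(C(=O)c2cccc(OS(=O)(=O)c3ccc(C)cc3)c2)c1O
F2 | step 7 | 3-{[5,7-dihydroxy-2,2-dimethyl-8-(3-methylbut-2-en-1-yl)-2H-chromen-6-yl]carbonyl}phenyl 4-methylbenzenesulfonate | CC(C)=CCc1c(O)c(C(=O)c2cccc(OS(=O)(=O)c3ccc(C)cc3)c2)c(O)c2c1OC(C)(C)C=C2
F3 | step 4 | 2-{3,5-dihydroxy-2-(3-methylbut-2-en-1-yl)-4-[3-(tosyloxy)benzoyl]phenoxy}-2-methylpropanoic acid | CC(C)=CCc1c(OC(C)(C)C(=O)O)cc(O)c(C(=O)c2cccc(OS(=O)(=O)c3ccc(C)cc3)c2)c1O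
F4 | step 3 | 3-{2,6-dihydroxy-4-[(2-methylbut-3-yn-2-yl)oxy]benzoyl}phenyl 4-methylbenzenesulfonate | C#CC(C)(C)Oc1cc(O)c(C(=O)c2cccc(OS(=O)(=O)c3ccc(C)cc3)c2)c(O)c1
F5 | step 3 | 3-{2,6-dihydroxy-4-[(2-methylbut-3-en-2-yl)oxy]benzoyl}phenyl 4-methylbenzenesulfonate | C=CC(C)(C)Oc1cc(O)c(C(=O)c2cccc(OS(=O)(=O)c3ccc(C)cc3)c2)c(O)c1
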